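**Strategy.** The synthesis rests on disconnecting the O1–C2 bond of the dihydrobenzofuran ring. C2 is benzylic to the guaiacyl ring and para to its C4' oxygen, so its carbinol ionises to a quinone-methide-type cation that the oxygen on C7a captures. One acid treatment therefore unmasks the phenol, closes the five-membered ring and sets C2 trans to the C3 hydroxymethyl group, whatever the carbinol configuration. The precursor is a 1-guaiacyl-2-arylpropane-1,3-diol whose aryl ring carries the bromide handle, a benzyl ether and a MOM-masked phenol; its one essential stereocentre (future C3) comes from an Evans aldol. The flavanone ring is attached afterwards by rhodium-catalysed asymmetric arylation of a chromone.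

Key step: step 9

Remark on the structures: the stereodescriptors were checked and no error was found. The target is the (2S)-flavanone carrying a (2R,3S)-trans-dihydrobenzofuran. The aryl-bearing carbon must be (S) in the diol, which is the (2R)-acyl centre of the aldol adduct (the priorities change on reduction), so the (R)-4-benzyl auxiliary is required.

Remark on the precursor design: an acid-labile phenol mask cannot be removed without triggering the ring closure, so the C7a phenol is carried as a MOM acetal into step 9 and the free phenol diol 16 is formed and consumed in the same flask.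

Assumption: the (S)-biaryl bisphosphine/rhodium catalyst of step 13 is taken to add the aryl group with the facial sense that (S)-BINAP-type rhodium catalysts show with cyclic enones, which corresponds to the (2S)-flavanone; the (R)-ligand would be used if the sense proves opposite.

**Route**

Step 1
Reactants: 1 2,3-dihydroxybenzaldehyde
Product: 2 3-(benzyloxy)-2-hydroxybenzaldehyde
Conditions: NaH (2.2 equiv), DMSO, 20 °C; BnBr (1.0 equiv); aq. HCl work-up
Reagents that add atoms: benzyl bromide, BrCc1ccccc1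
Why: After double deprotonation of 1 the 3-oxide, which is not conjugated with the aldehyde, is the more nucleophilic oxygen, so one equivalent of benzyl bromide should alkylate O3 selectively (Williamson etherification).

Step 2
Reactants: 2 3-(benzyloxy)-2-hydroxybenzaldehyde
Product: 3 3-(benzyloxy)-5-bromo-2-hydroxybenzaldehyde
Conditions: Br2 (1.05 equiv), NaOAc, AcOH, 20 °C
Reagents that add atoms: bromine, BrBr
Why: Electrophilic aromatic bromination should go to C5, which is para to the free hydroxyl and meta to the aldehyde, as it does with the analogous 3-methoxy compound.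

Step 3
Reactants: 3 3-(benzyloxy)-5-bromo-2-hydroxybenzaldehyde
Product: 4 3-(benzyloxy)-5-bromo-2-(methoxymethoxy)benzaldehyde
Conditions: MOMCl, i-Pr2NEt, CH2Cl2, 0 to 40 °C
Reagents that add atoms: chloromethyl methyl ether, COCCl
Why: O-Alkylation of the phenol with the reactive chloromethyl ether gives an acetal that is stable to the basic and hydride steps ahead and is removed by the acid of the key step.

Step 4
Reactants: 4 3-(benzyloxy)-5-bromo-2-(methoxymethoxy)benzaldehyde
Product: 6 2-[3-(benzyloxy)-5-bromo-2-(methoxymethoxy)phenyl]acetonitrile, via tosyl-enamide 5 (not isolated)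
Conditions: TosMIC, t-BuOK, DME, −40 °C; then MeOH, 65 °C
Reagents that add atoms: p-toluenesulfonylmethyl isocyanide (TosMIC), Cc1ccc(cc1)S(=O)(=O)C[N+]#[C-]
Why: Van Leusen reductive cyanation: the TosMIC anion adds to the aldehyde, the oxazoline opens to the N-formyl tosyl-enamide 5, and methanolysis removes the formyl group and sulfinate to leave the nitrile with one more carbon.

Step 5
Reactants: 6 2-[3-(benzyloxy)-5-bromo-2-(methoxymethoxy)phenyl]acetonitrile
Product: 7 2-[3-(benzyloxy)-5-bromo-2-(methoxymethoxy)phenyl]acetic acid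
Conditions: KOH, EtOH–H2O, reflux; then 1 M HCl to pH 3, 0 °C
Reagents that add atoms: potassium hydroxide, [K+].[OH-]; water, O
Why: Alkaline nitrile hydrolysis should give the arylacetic acid, since the acetal, the benzyl ether and the aryl bromide are inert to hydroxide and the cold brief acidification spares the acetal.

Step 6
Reactants: 7 2-[3-(benzyloxy)-5-bromo-2-(methoxymethoxy)phenyl]acetic acid; 8 (4R)-4-benzyl-1,3-oxazolidin-2-one
Product: 10 (4R)-4-benzyl-3-{2-[3-(benzyloxy)-5-bromo-2-(methoxymethoxy)phenyl]acetyl}-1,3-oxazolidin-2-one, via mixed pivalic anhydride 9 (not isolated)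
Conditions: PivCl, Et3N, THF, −20 °C; then LiCl, 8, 20 °C
Reagents that add atoms: none
Why: N-Acylation of the oxazolidinone through the mixed anhydride, in which the auxiliary nitrogen (activated by LiCl/Et3N) attacks the unhindered arylacetyl carbonyl and not the pivaloyl one.

Step 7
Reactants: 10 (4R)-4-benzyl-3-{2-[3-(benzyloxy)-5-bromo-2-(methoxymethoxy)phenyl]acetyl}-1,3-oxazolidin-2-one; 11 4-(benzyloxy)-3-methoxybenzaldehyde
Product: 14 (4R)-4-benzyl-3-{(2R,3R)-3-[4-(benzyloxy)-3-methoxyphenyl]-2-[3-(benzyloxy)-5-bromo-2-(methoxymethoxy)phenyl]-3-hydroxypropanoyl}-1,3-oxazolidin-2-one, via dibutylboron enolate 12 (not isolated), via dibutylboron aldolate 13 (not isolated)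
Conditions: Bu2BOTf, i-Pr2NEt, CH2Cl2, −78 to 0 °C; 11, −78 to 0 °C; then pH 7 buffer, MeOH, H2O2, 0 °C
Reagents that add atoms: none
Why: Evans boron aldol: the Z-enolate reacts through a closed Zimmerman–Traxler chair on the face away from the auxiliary benzyl group, which should give the syn adduct and fix the aryl-bearing carbon (future C3) as (2R); the carbinol configuration is of no consequence later.

Step 8
Reactants: 14 (4R)-4-benzyl-3-{(2R,3R)-3-[4-(benzyloxy)-3-methoxyphenyl]-2-[3-(benzyloxy)-5-bromo-2-(methoxymethoxy)phenyl]-3-hydroxypropanoyl}-1,3-oxazolidin-2-one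
Product: 15 (1R,2S)-1-[4-(benzyloxy)-3-methoxyphenyl]-2-[3-(benzyloxy)-5-bromo-2-(methoxymethoxy)phenyl]propane-1,3-diol
Conditions: LiBH4, MeOH (2 equiv), THF, 0 °C
Reagents that add atoms: none
Why: Reductive auxiliary removal: LiBH4 attacks the exocyclic imide carbonyl selectively and should give the primary alcohol without touching either stereocentre, the aryl bromide or the ethers.

Step 9
Reactants: 15 (1R,2S)-1-[4-(benzyloxy)-3-methoxyphenyl]-2-[3-(benzyloxy)-5-bromo-2-(methoxymethoxy)phenyl]propane-1,3-diol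
Product: 18 [(2R,3S)-7-(benzyloxy)-2-[4-(benzyloxy)-3-methoxyphenyl]-5-bromo-2,3-dihydro-1-benzofuran-3-yl]methanol, via phenol diol 16 (not isolated), via benzylic cation 17 (not isolated)
Conditions: HCl (1.25 M in MeOH, 5 equiv), MeOH–THF, 0 to 40 °C
Reagents that add atoms: none
Why: Methanolic HCl cleaves the MOM acetal to phenol 16 and protonates the benzylic hydroxyl, whose loss gives cation 17, delocalised onto the para benzyloxy oxygen of the guaiacyl ring; the phenol oxygen on the future C7a then attacks this carbon and forms O1–C2 (capture by the acetal oxygen with loss of the methoxymethyl group would lead to the same product). The closest known reaction type is the acid-promoted cyclodehydration of 1-aryl-2-(2-hydroxyaryl)propane-1,3-diols to trans-2-aryl-3-(hydroxymethyl)-2,3-dihydrobenzofurans, an SN1 etherification. The dihydrofuran ring closes in a 5-exo-trig mode, the oxygen adding to the exocyclic quinone-methide carbon. The new C2 stereocentre is controlled by the existing C3 centre: the guaiacyl group should take the face anti to CH2OH, both kinetically and because the closure is reversible under acid, so the trans (2R,3S) ring results, and since the carbinol centre becomes planar either epimer of the diol converges on it. The step needs trans diastereoselectivity and chemoselectivity for the phenol oxygen; the primary hydroxyl cannot compete because it would have to form an oxetane, and the mild protic acid leaves the benzyl ethers and the aryl bromide intact.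

Step 10
Reactants: 18 [(2R,3S)-7-(benzyloxy)-2-[4-(benzyloxy)-3-methoxyphenyl]-5-bromo-2,3-dihydro-1-benzofuran-3-yl]methanol
Product: 19 {(2R,3S)-7-(benzyloxy)-2-[4-(benzyloxy)-3-methoxyphenyl]-3-(hydroxymethyl)-2,3-dihydro-1-benzofuran-5-yl}boronic acid
Conditions: B2(OH)4 (3 equiv), chloro(2-dicyclohexylphosphino-2',4',6'-triisopropyl-1,1'-biphenyl)[2-(2'-amino-1,1'-biphenyl)]palladium (2 mol %), XPhos (4 mol %), KOAc, EtOH, 80 °C
Reagents that add atoms: tetrahydroxydiboron, OB(O)B(O)O
Why: Miyaura-type palladium-catalysed borylation (oxidative addition into C–Br, acetate-assisted transmetalation from the diboron, reductive elimination) should give the free boronic acid directly and tolerates the hydroxyl and benzyl ether groups.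

Step 11
Reactants: 20 2',4',6'-trihydroxyacetophenone
Product: 21 1-[2,4-bis(benzyloxy)-6-hydroxyphenyl]ethan-1-one
Conditions: BnBr (2.1 equiv), K2CO3, DMF, 20 °C
Reagents that add atoms: benzyl bromide, BrCc1ccccc1
Why: Williamson benzylation with two equivalents should leave one ortho hydroxyl free, because after the first ortho benzylation the remaining one is hydrogen-bonded to the ketone and is the least nucleophilic oxygen.

Step 12
Reactants: 21 1-[2,4-bis(benzyloxy)-6-hydroxyphenyl]ethan-1-one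
Product: 23 5,7-bis(benzyloxy)-4H-chromen-4-one, via enaminone 22 (not isolated)
Conditions: DMF-DMA, toluene, 100 °C; then conc. HCl, CH2Cl2, 40 °C
Reagents that add atoms: N,N-dimethylformamide dimethyl acetal, COC(OC)N(C)C
Why: Enaminone route to chromones: the methyl ketone condenses with the amide acetal to 22, and acid promotes addition of the phenol to the enaminone carbon with loss of dimethylamine to close the pyranone ring.

Step 13
Reactants: 19 {(2R,3S)-7-(benzyloxy)-2-[4-(benzyloxy)-3-methoxyphenyl]-3-(hydroxymethyl)-2,3-dihydro-1-benzofuran-5-yl}boronic acid; 23 5,7-bis(benzyloxy)-4H-chromen-4-one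
Product: 24 (2S)-5,7-bis(benzyloxy)-2-{(2R,3S)-7-(benzyloxy)-2-[4-(benzyloxy)-3-methoxyphenyl]-3-(hydroxymethyl)-2,3-dihydro-1-benzofuran-5-yl}-2,3-dihydro-4H-chromen-4-one
Conditions: [Rh(OH)(cod)]2 (3 mol %), (S)-2,2'-bis[bis(3,4,5-trifluorophenyl)phosphino]-6,6'-dimethoxy-1,1'-biphenyl (6.6 mol %), 23 (2 equiv), toluene–H2O, 30 °C
Reagents that add atoms: none
Why: Rhodium-catalysed asymmetric conjugate addition of an arylboronic acid to a chromone (Hayashi–Miyaura reaction): boron-to-rhodium transmetalation, enantioface-selective carbometalation of the C2=C3 bond and protonolysis by water should set flavanone C2 as (S) under catalyst control, the remote centres of 19 having little influence, while the base-free medium avoids ring-opening of the flavanone.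

Step 14
Reactants: 24 (2S)-5,7-bis(benzyloxy)-2-{(2R,3S)-7-(benzyloxy)-2-[4-(benzyloxy)-3-methoxyphenyl]-3-(hydroxymethyl)-2,3-dihydro-1-benzofuran-5-yl}-2,3-dihydro-4H-chromen-4-one
Product: 25 Silyhermin B
Conditions: H2 (1 atm), 10 % Pd/C, EtOAc–MeOH, 20 °C
Reagents that add atoms: none
Why: Catalytic hydrogenolysis should remove all four benzyl ethers, since the cyclic benzylic C–O bonds of the dihydrobenzofuran and flavanone rings and the hydrogen-bonded ketone react much more slowly, so no stereocentre is touched.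

**Compound list**

1 | 2,3-dihydroxybenzaldehyde | O=Cc1cccc(O)c1O | starting material
2 | 3-(benzyloxy)-2-hydroxybenzaldehyde | O=Cc1cccc(OCc2ccccc2)c1O | intermediate
3 | 3-(benzyloxy)-5-bromo-2-hydroxybenzaldehyde | O=Cc1cc(Br)cc(OCc2ccccc2)c1O | intermediate
4 | 3-(benzyloxy)-5-bromo-2-(methoxymethoxy)benzaldehyde | COCOc1c(C=O)cc(Br)cc1OCc1ccccc1 | intermediate
5 | N-{2-[3-(benzyloxy)-5-bromo-2-(methoxymethoxy)phenyl]-1-(4-methylbenzenesulfonyl)ethenyl}formamide (tosyl-enamide, alkene geometry immaterial) | O=CNC(=Cc1cc(Br)cc(OCc2ccccc2)c1OCOC)S(=O)(=O)c1ccc(C)cc1 | intermediate (not isolated)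
6 | 2-[3-(benzyloxy)-5-bromo-2-(methoxymethoxy)phenyl]acetonitrile | N#CCc1cc(Br)cc(OCc2ccccc2)c1OCOC | intermediate
7 | 2-[3-(benzyloxy)-5-bromo-2-(methoxymethoxy)phenyl]acetic acid | OC(=O)Cc1cc(Br)cc(OCc2ccccc2)c1OCOC | intermediate
8 | (4R)-4-benzyl-1,3-oxazolidin-2-one | O=C1OC[C@@H](Cc2ccccc2)N1 | starting material
9 | 2-[3-(benzyloxy)-5-bromo-2-(methoxymethoxy)phenyl]acetic pivalic anhydride | CC(C)(C)C(=O)OC(=O)Cc1cc(Br)cc(OCc2ccccc2)c1OCOC | intermediate (not isolated)
10 | (4R)-4-benzyl-3-{2-[3-(benzyloxy)-5-bromo-2-(methoxymethoxy)phenyl]acetyl}-1,3-oxazolidin-2-one | O=C1OC[C@@H](Cc2ccccc2)N1C(=O)Cc1cc(Br)cc(OCc2ccccc2)c1OCOC | intermediate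
11 | 4-(benzyloxy)-3-methoxybenzaldehyde | COc1cc(C=O)ccc1OCc1ccccc1 | starting material
12 | (Z)-dibutylboron enolate of 10 | CCCCB(CCCC)O/C(=C\c1cc(Br)cc(OCc2ccccc2)c1OCOC)N1[C@H](Cc2ccccc2)COC1=O | intermediate (not isolated)
13 | O-dibutylboryl aldolate of 14 | O=C1OC[C@@H](Cc2ccccc2)N1C(=O)[C@H](c1cc(Br)cc(OCc2ccccc2)c1OCOC)[C@@H](OB(CCCC)CCCC)c1ccc(OCc2ccccc2)c(OC)c1 | intermediate (not isolated)
14 | (4R)-4-benzyl-3-{(2R,3R)-3-[4-(benzyloxy)-3-methoxyphenyl]-2-[3-(benzyloxy)-5-bromo-2-(methoxymethoxy)phenyl]-3-hydroxypropanoyl}-1,3-oxazolidin-2-one | O=C1OC[C@@H](Cc2ccccc2)N1C(=O)[C@H](c1cc(Br)cc(OCc2ccccc2)c1OCOC)[C@@H](O)c1ccc(OCc2ccccc2)c(OC)c1 | intermediate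
15 | (1R,2S)-1-[4-(benzyloxy)-3-methoxyphenyl]-2-[3-(benzyloxy)-5-bromo-2-(methoxymethoxy)phenyl]propane-1,3-diol | COc1cc([C@H](O)[C@H](CO)c2cc(Br)cc(OCc3ccccc3)c2OCOC)ccc1OCc1ccccc1 | intermediate
16 | (1R,2S)-1-[4-(benzyloxy)-3-methoxyphenyl]-2-[3-(benzyloxy)-5-bromo-2-hydroxyphenyl]propane-1,3-diol | COc1cc([C@H](O)[C@H](CO)c2cc(Br)cc(OCc3ccccc3)c2O)ccc1OCc1ccccc1 | intermediate (not isolated)
17 | benzylic cation (quinone-methide oxocarbenium) derived from 16 | COc1cc([CH+][C@H](CO)c2cc(Br)cc(OCc3ccccc3)c2O)ccc1OCc1ccccc1 | intermediate (not isolated)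
18 | [(2R,3S)-7-(benzyloxy)-2-[4-(benzyloxy)-3-methoxyphenyl]-5-bromo-2,3-dihydro-1-benzofuran-3-yl]methanol | COc1cc([C@@H]2Oc3c(OCc4ccccc4)cc(Br)cc3[C@H]2CO)ccc1OCc1ccccc1 | intermediate
19 | {(2R,3S)-7-(benzyloxy)-2-[4-(benzyloxy)-3-methoxyphenyl]-3-(hydroxymethyl)-2,3-dihydro-1-benzofuran-5-yl}boronic acid | COc1cc([C@@H]2Oc3c(OCc4ccccc4)cc(B(O)O)cc3[C@H]2CO)ccc1OCc1ccccc1 | intermediate
20 | 2',4',6'-trihydroxyacetophenone | CC(=O)c1c(O)cc(O)cc1O | starting material
21 | 1-[2,4-bis(benzyloxy)-6-hydroxyphenyl]ethan-1-one | CC(=O)c1c(O)cc(OCc2ccccc2)cc1OCc1ccccc1 | intermediate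
22 | (E)-1-[2,4-bis(benzyloxy)-6-hydroxyphenyl]-3-(dimethylamino)prop-2-en-1-one | CN(C)/C=C/C(=O)c1c(O)cc(OCc2ccccc2)cc1OCc1ccccc1 | intermediate (not isolated)
23 | 5,7-bis(benzyloxy)-4H-chromen-4-one | O=c1ccoc2cc(OCc3ccccc3)cc(OCc3ccccc3)c12 | intermediate
24 | (2S)-5,7-bis(benzyloxy)-2-{(2R,3S)-7-(benzyloxy)-2-[4-(benzyloxy)-3-methoxyphenyl]-3-(hydroxymethyl)-2,3-dihydro-1-benzofuran-5-yl}-2,3-dihydro-4H-chromen-4-one | COc1cc([C@@H]2Oc3c(OCc4ccccc4)cc([C@@H]4CC(=O)c5c(OCc6ccccc6)cc(OCc6ccccc6)cc5O4)cc3[C@H]2CO)ccc1OCc1ccccc1 | intermediate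
25 | Silyhermin B, (2S)-5,7-dihydroxy-2-[(2R,3S)-7-hydroxy-2-(4-hydroxy-3-methoxyphenyl)-3-(hydroxymethyl)-2,3-dihydro-1-benzofuran-5-yl]-2,3-dihydro-4H-chromen-4-one | COc1cc([C@@H]2Oc3c(O)cc([C@@H]4CC(=O)c5c(O)cc(O)cc5O4)cc3[C@H]2CO)ccc1O | target

**Step count and risks**

Total step count: 14. Longest linear sequence: 12 steps (steps 1 to 10, then 13 and 14); steps 11 and 12 form the two-step chromone branch.

Steps most likely to fail:

1. Step 13. Carbometalation of the electron-rich 5,7-dialkoxychromone may be slow, so that protodeboronation consumes the limiting boronic acid; facial selectivity may also be insufficient, or the flavanone may ring-open and lose its configuration. The fallback builds the flavanone by the chalcone route and gives up catalyst control of its C2 centre. It sets out from 18: bromine–lithium exchange (n-BuLi, 2.2 equiv, THF, −78 °C) and quenching with DMF should give (2R,3S)-7-(benzyloxy)-2-[4-(benzyloxy)-3-methoxyphenyl]-3-(hydroxymethyl)-2,3-dihydro-1-benzofuran-5-carbaldehyde F1. Claisen–Schmidt condensation of this aldehyde with acetophenone 21 (KOH, EtOH, 20 °C) should give (E)-1-[2,4-bis(benzyloxy)-6-hydroxyphenyl]-3-{(2R,3S)-7-(benzyloxy)-2-[4-(benzyloxy)-3-methoxyphenyl]-3-(hydroxymethyl)-2,3-dihydro-1-benzofuran-5-yl}prop-2-en-1-one F2. Oxa-Michael ring closure (NaOAc, EtOH, reflux) should then give 24 together with its flavanone epimer, (2R)-5,7-bis(benzyloxy)-2-{(2R,3S)-7-(benzyloxy)-2-[4-(benzyloxy)-3-methoxyphenyl]-3-(hydroxymethyl)-2,3-dihydro-1-benzofuran-5-yl}-2,3-dihydro-4H-chromen-4-one F3, to be separated by preparative HPLC. The route is rejoined at 24.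

2. Step 9. While acetal cleavage is still incomplete, the benzylic cation may fragment with loss of formaldehyde to a stilbene or alkylate an electron-rich arene intermolecularly. The fallback ionises an ester leaving group under aprotic Lewis-acid conditions with the hydroxymethyl group blocked. It sets out from 15: acetylation (Ac2O, pyridine, DMAP) should give (1R,2S)-1-[4-(benzyloxy)-3-methoxyphenyl]-2-[3-(benzyloxy)-5-bromo-2-(methoxymethoxy)phenyl]propane-1,3-diyl diacetate F4. BF3·OEt2 in CH2Cl2 at −40 °C should ionise the benzylic acetate, and the acetal oxygen should close the ring with loss of its methoxymethyl group to give [(2R,3S)-7-(benzyloxy)-2-[4-(benzyloxy)-3-methoxyphenyl]-5-bromo-2,3-dihydro-1-benzofuran-3-yl]methyl acetate F5. Methanolysis (K2CO3, MeOH) returns to the route at 18.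

3. Step 8. The lithium aldolate may undergo retro-aldol cleavage, or the alpha-aryl centre may epimerise, before hydride is delivered. The fallback caps the carbinol first. It sets out from 14: silylation (TESOTf, 2,6-lutidine, CH2Cl2, −78 °C) should give (4R)-4-benzyl-3-{(2R,3R)-3-[4-(benzyloxy)-3-methoxyphenyl]-2-[3-(benzyloxy)-5-bromo-2-(methoxymethoxy)phenyl]-3-[(triethylsilyl)oxy]propanoyl}-1,3-oxazolidin-2-one F6. LiBH4 reduction should give (2S,3R)-3-[4-(benzyloxy)-3-methoxyphenyl]-2-[3-(benzyloxy)-5-bromo-2-(methoxymethoxy)phenyl]-3-[(triethylsilyl)oxy]propan-1-ol F7. The methanolic HCl of step 9 should then remove the silyl ether and the acetal and close the ring, so the route is rejoined at 18.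

Further compounds
F1 | step 13 | (2R,3S)-7-(benzyloxy)-2-[4-(benzyloxy)-3-methoxyphenyl]-3-(hydroxymethyl)-2,3-dihydro-1-benzofuran-5-carbaldehyde | COc1cc([C@@H]2Oc3c(OCc4ccccc4)cc(C=O)cc3[C@H]2CO)ccc1OCc1ccccc1
F2 | step 13 | (E)-1-[2,4-bis(benzyloxy)-6-hydroxyphenyl]-3-{(2R,3S)-7-(benzyloxy)-2-[4-(benzyloxy)-3-methoxyphenyl]-3-(hydroxymethyl)-2,3-dihydro-1-benzofuran-5-yl}prop-2-en-1-one | COc1cc([C@@H]2Oc3c(OCc4ccccc4)cc(/C=C/C(=O)c4c(O)cc(OCc5ccccc5)cc4OCc4ccccc4)cc3[C@H]2CO)ccc1OCc1ccccc1
F3 | step 13 | (2R)-5,7-bis(benzyloxy)-2-{(2R,3S)-7-(benzyloxy)-2-[4-(benzyloxy)-3-methoxyphenyl]-3-(hydroxymethyl)-2,3-dihydro-1-benzofuran-5-yl}-2,3-dihydro-4H-chromen-4-one | COc1cc([C@@H]2Oc3c(OCc4ccccc4)cc([C@H]4CC(=O)c5c(OCc6ccccc6)cc(OCc6ccccc6)cc5O4)cc3[C@H]2CO)ccc1OCc1ccccc1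
F4 | step 9 | (1R,2S)-1-[4-(benzyloxy)-3-methoxyphenyl]-2-[3-(benzyloxy)-5-bromo-2-(methoxymethoxy)phenyl]propane-1,3-diyl diacetate | COc1cc([C@H](OC(C)=O)[C@H](COC(C)=O)c2cc(Br)cc(OCc3ccccc3)c2OCOC)ccc1OCc1ccccc1
F5 | step 9 | [(2R,3S)-7-(benzyloxy)-2-[4-(benzyloxy)-3-methoxyphenyl]-5-bromo-2,3-dihydro-1-benzofuran-3-yl]methyl acetate | COc1cc([C@@H]2Oc3c(OCc4ccccc4)cc(Br)cc3[C@H]2COC(C)=O)ccc1OCc1ccccc1
F6 | step 8 | (4R)-4-benzyl-3-{(2R,3R)-3-[4-(benzyloxy)-3-methoxyphenyl]-2-[3-(benzyloxy)-5-bromo-2-(methoxymethoxy)phenyl]-3-[(triethylsilyl)oxy]propanoyl}-1,3-oxazolidin-2-one | O=C1OC[C@@H](Cc2ccccc2)N1C(=O)[C@H](c1cc(Br)cc(OCc2ccccc2)c1OCOC)[C@@H](O[Si](CC)(CC)CC)c1ccc(OCc2ccccc2)c(OC)c1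
F7 | step 8 | (2S,3R)-3-[4-(benzyloxy)-3-methoxyphenyl]-2-[3-(benzyloxy)-5-bromo-2-(methoxymethoxy)phenyl]-3-[(triethylsilyl)oxy]propan-1-ol | COc1cc([C@H](O[Si](CC)(CC)CC)[C@H](CO)c2cc(Br)cc(OCc3ccccc3)c2OCOC)ccc1OCc1ccccc1
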